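## Structural features

The target is a biflavanone, (2S,2''S)-2,3,2'',3''-tetrahydrohinokiflavone: two (2S)-naringenin units joined by a diaryl ether from O4' of ring B of unit 1 to C6'' of ring A of unit 2. Each unit has a phloroglucinol-type ring A fused to a dihydropyranone ring C and a para-oxygenated aryl group at C2. The two stereocentres, C2 and C2'', are benzylic C–O carbons separated by the para-phenylene ether bridge, so neither can control the other and each must be set by a reagent. Both are fragile, because the O1–C2 bond lies beta to the C4 ketone: base (through the C3 enolate) or a strong Lewis acid opens ring C to the 2'-hydroxychalcone and erases the centre, and the para oxygen on the C2 aryl group makes this easier. The five free phenols, two of them chelated to the ketones, are the other sensitive groups. The real difficulty is regiochemical: ring A of unit 2 is a 1,2,3,5-tetraoxygenated benzene with O5'', O6'' and O7'' contiguous, and closure of a 2',6'-dihydroxyaryl enone could engage either ortho oxygen and give the 6''- or the 8''-aryloxy isomer. The key step exploits the fact that the pyranone is fused to the C4a''–C8a'' edge and that C5'', next to C4a'', carries an oxygen. An aryne across that edge is polarised by the C5'' alkoxy group, so an alkoxide bonds to C8a'' and the acyl carbon to C4a''.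

## Logic of the disconnections

29 ⇒ 28. The five phenolic O–H bonds are traced back to O–benzyl bonds. All phenols then carry one group that leaves under neutral hydrogenolysis, so the last step needs neither acid nor base near the two O1–C2 bonds. The skeleton is not simplified; the forward step must cleave primary benzyl ethers faster than the secondary benzylic ring ethers.

28 ⇒ 21 + 26. Ring C of unit 1 is opened at O1–C8a and C4–C4a. This separates ring A of unit 1 as an aryne equivalent from a beta-hydroxy ester that already holds C2 in its final configuration. The benzyloxy group flanking the aryne fixes the 5,7-pattern. The forward step must release an alkoxide in a molecule that contains the enolisable ketone of unit 2 without opening that ring.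

21 ⇒ 20 ⇒ 19. The carbinol C–H bond is cut back to a ketone, so the stereocentre comes from a catalyst-controlled hydrogenation. The bond between the benzylic carbonyl carbon and the CH2 group is cut back to an aldehyde, which is homologated with a diazoacetate. The forward steps must reduce the chelating beta-keto ester but not the C4'' ketone, and homologate the aldehyde but not the ketone.

19 ⇒ 18. The aldehyde is masked as a cyclic acetal so that it survives organolithium reagents, fluoride, alkoxide and the aryne. The unmasking must be mild enough for ring C of unit 2.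

18 ⇒ 13 + 16. Ring C of unit 2 is opened at O1''–C8a'' and C4''–C4a''. This is the strategic cut: the 6''-aryloxy regiochemistry is written into the position of the silyl and triflate groups of 13, and the stereocentre is bought in 16 before the ring exists. The forward step must add the alkoxide to the aryne carbon remote from the flanking alkoxy group and must trap the aldolate before it fragments or eliminates.

16 ⇒ 15 ⇒ 14. The carbinol is again traced to a beta-keto ester, and the ester carbon to a carbonate acylation of a methyl ketone. Both steps are standard; the hydrogenation must be highly enantioselective.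

13 ⇒ 10 ⇒ 9. The C–Si and O–S bonds are cut back to an ortho-bromophenol (silyl shift from oxygen to carbon, then triflation), and the C–Br bond to the phenol. The phenol ring has only two open positions and they are equivalent, so the bromination has no regiochemical choice; it must stop at the monobromide.

9 ⇒ 6 ⇒ 5 ⇒ 4 ⇒ 3. The phenolic C–O bond is traced to a C–Br bond that marks this carbon from the start. The acetal and the two benzyl ethers are then removed in the retrosynthetic sense, and the benzyl ethers are traced to the methyl ethers of a cheap building block. The exchange is placed on an achiral, robust intermediate.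

3 ⇒ 1 + 2. The diaryl ether C–O bond is cut next to the ring that carries the formyl group, which activates fluoride displacement. The hindered, doubly ortho-substituted phenoxide must act as the nucleophile.

26 ⇒ 23 ⇒ 22. The same silyl-shift and bromination logic gives the aryne equivalent of ring A of unit 1. Here the bromination must choose the carbon ortho to the hydroxyl over the carbon para to it.

## Other disconnections considered

Alternative 1: Both O1–C2 bonds are cut and each C2 is traced to the beta carbon of an E-enone, which leads to the protected bis-chalcone A1. In the forward key step poly-L-leucine with urea–hydrogen peroxide would epoxidise both enones to the bis[(alphaR,betaS)-epoxy ketone] A2. Each oxirane would then be opened reductively at the carbon next to the carbonyl, the allyl ethers removed, and the rings closed with inversion at the benzylic carbon. In its favour, one catalytic operation sets both benzylic C–O centres, and a two-directional reaction tends to raise the enantiomeric purity of the doubly correct product at the cost of a separable diastereomer. On these two points it is better than the chosen plan, which needs two separate hydrogenations. Against it, the enones of A1 carry aryl ketones with two ortho alkoxy groups; these are twisted and electron-rich, a poor fit for this epoxidation. Four stereocentres are made and two are destroyed, which costs a regioselective reduction, a deallylation and an invertive closure on each half. The regiochemical problem of unit 2 is also only moved, since the two ortho oxygens of its aryl ketone must be told apart (allyl against benzyl) when A1 is built. In the chosen plan the aryne fixes that choice by the position of the silyl and triflate groups in 13. On mechanism, the chosen plan closes the ring with strong bases present and must show that the aldolate survives. Alternative 1 closes under neutral conditions and is safer on that point, but its adjustment of oxidation state makes it longer after the stereochemical step.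

Alternative 2: Both C3–C4 bonds are cut. Each ring C is traced to a 1-silyloxyvinyl group on ring A and an (S)-1-arylallyl ether on the neighbouring oxygen, giving the bis(diene) A3. In the forward key step the second-generation Grubbs catalyst would close both rings to the bis(silyl enol ether) A4, which mild desilylation would convert into the protected target. In its favour, the closure is neutral, the ketone is born masked as an enol ether so no enolisable flavanone is exposed to base, and both rings form in one operation. On the safety of the stereocentres during ring closure it is better than the chosen plan. Against it, the metathesis must join a 1,1-disubstituted silyl enol ether flanked by two ortho substituents, a slow case that has to work twice. The stereocentres must first be installed as secondary allylic benzylic aryl ethers on hindered ortho-acyl phenols, which are prone to ionisation and to sigmatropic shift. The two ortho oxygens of ring A of unit 2 must again be differentiated before the allyl ether is made. On structure, both plans carry a preformed C2 centre into the ring closure, and they are equal in that respect. On step economy the chosen plan is shorter, because 13 and 16 each come from simple materials without unsymmetrical protection of a phloroglucinol ring.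

Alternative 3: Ring A of unit 1 is cut into three acetate units, leaving the cinnamic acid A5 that already carries the complete unit 2. In the forward key step a 4-coumarate ligase would activate A5 as its thioester and chalcone synthase would extend it with three malonyl thioester units and close the ring by Claisen cyclisation to the chalcone A6. Ring closure to the flavanone would follow, ideally by chalcone isomerase. In its favour, four C–C bonds and an unprotected phloroglucinol ring form in water without protecting groups, and an isomerase would set C2 as S. On protecting-group economy for unit 1 it is better than the chosen plan, and on the regiochemistry of ring A of unit 1 the two are equal. Against it, A5 is far larger than the natural 4-hydroxycinnamoyl starter, so acceptance by both enzymes is doubtful without enzyme engineering. Non-enzymatic closure of A6 would give both C2 epimers. The flavanone of A5 would sit for long periods in buffer, where it can slowly equilibrate with its chalcone. A5 also still requires the whole chemical synthesis of unit 2, including the regiochemical problem at C6''. The enzymatic step is therefore no substitute for the key step of the chosen plan. It could only replace the second annulation sequence, and with less predictable scope.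

Key step: step 10

Remarks on the chemistry:
- All phenolic oxygens are carried as benzyl ethers. The two methyl ethers brought in by the cheapest ring A building block are exchanged at an achiral stage (steps 2 and 3), because a late Lewis-acid demethylation next to two ring-opening-prone C2 centres is judged unsafe.
- 4-Bromo-2,6-dimethoxyphenol 1 and 3,5-bis(benzyloxy)phenol 22 are taken to be catalogue compounds.
- Only species that accumulate between reagent additions are numbered as intermediates; arynes and aryl anions are treated in the Why lines.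
- With RuCl2[(R)-BINAP] the usual facial preference for beta-keto esters is assumed. It corresponds to the (S) descriptor for 3-aryl-3-hydroxy esters, because aryl outranks the CH2CO2R group.

## Route

Step 1
Reactants: 1 4-bromo-2,6-dimethoxyphenol; 2 4-fluorobenzaldehyde
Product: 3 4-(4-bromo-2,6-dimethoxyphenoxy)benzaldehyde
Conditions: K2CO3, DMF, 120 °C
Reagents that add atoms: none
Why: Nucleophilic aromatic substitution (addition–elimination): the hindered phenoxide of 1 displaces fluoride para to the formyl group, while the unactivated C–Br bond is inert. The bromine marks the carbon that later carries the triflate oxygen, so that position needs no protecting group.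

Step 2
Reactants: 3 4-(4-bromo-2,6-dimethoxyphenoxy)benzaldehyde
Product: 4 4-(4-bromo-2,6-dihydroxyphenoxy)benzaldehyde
Conditions: BBr3, CH2Cl2, −78 °C → rt; H2O
Reagents that add atoms: none
Why: Lewis-acid cleavage of aryl methyl ethers; the diaryl ether and the aryl bromide are inert and the complexed aldehyde is released on hydrolysis. The demethylation is done here, on an achiral compound, so that none is needed once the flavanone stereocentres exist.

Step 3
Reactants: 4 4-(4-bromo-2,6-dihydroxyphenoxy)benzaldehyde
Product: 5 4-[2,6-bis(benzyloxy)-4-bromophenoxy]benzaldehyde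
Conditions: BnBr, K2CO3, DMF, 50 °C
Reagents that add atoms: benzyl bromide, BrCc1ccccc1
Why: Williamson etherification of both phenols. The benzyl ethers are stable to every later step and are all removed together in step 17.

Step 4
Reactants: 5 4-[2,6-bis(benzyloxy)-4-bromophenoxy]benzaldehyde
Product: 6 2-{4-[2,6-bis(benzyloxy)-4-bromophenoxy]phenyl}-1,3-dioxolane
Conditions: HOCH2CH2OH, p-TsOH (cat.), toluene, reflux, Dean–Stark
Reagents that add atoms: ethylene glycol, OCCO
Why: Acid-catalysed acetalisation with azeotropic removal of water. The dioxolane protects the aldehyde from n-BuLi (steps 5 and 7) and from the alkoxide and aryne of step 10.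

Step 5
Reactants: 6 2-{4-[2,6-bis(benzyloxy)-4-bromophenoxy]phenyl}-1,3-dioxolane
Product: 9 3,5-bis(benzyloxy)-4-[4-(1,3-dioxolan-2-yl)phenoxy]phenol, via aryllithium 7 (not isolated), via dimethyl arylboronate 8 (not isolated)
Conditions: n-BuLi, THF, −78 °C; B(OMe)3, −78 → 0 °C; H2O2, aq. NaOH, 0 °C → rt
Reagents that add atoms: hydrogen peroxide, OO
Why: Bromine–lithium exchange, borylation of the aryllithium and oxidative 1,2-shift of the aryl group from boron to oxygen turn C–Br into C–OH at a fixed position. Benzyl ethers and the acetal tolerate n-BuLi at −78 °C and alkaline peroxide.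

Step 6
Reactants: 9 3,5-bis(benzyloxy)-4-[4-(1,3-dioxolan-2-yl)phenoxy]phenol
Product: 10 3,5-bis(benzyloxy)-2-bromo-4-[4-(1,3-dioxolan-2-yl)phenoxy]phenol
Conditions: NBS (1.0 equiv), i-Pr2NH (cat.), CH2Cl2, −78 → 0 °C
Reagents that add atoms: N-bromosuccinimide, O=C1CCC(=O)N1Br
Why: Amine-assisted electrophilic bromination ortho to the free phenol. The only open positions of the most electron-rich ring are the two equivalent carbons ortho to the hydroxyl, so one equivalent of NBS at low temperature should give the monobromide.

Step 7
Reactants: 10 3,5-bis(benzyloxy)-2-bromo-4-[4-(1,3-dioxolan-2-yl)phenoxy]phenol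
Product: 13 3,5-bis(benzyloxy)-4-[4-(1,3-dioxolan-2-yl)phenoxy]-2-(trimethylsilyl)phenyl trifluoromethanesulfonate, via aryl trimethylsilyl ether 11 (not isolated), via lithium silylphenoxide 12 (not isolated)
Conditions: (Me3Si)2NH, THF, 65 °C, then evaporate; n-BuLi, THF, −78 °C; PhNTf2, −78 °C → rt
Reagents that add atoms: hexamethyldisilazane, C[Si](C)(C)N[Si](C)(C)C; N-phenylbis(trifluoromethanesulfonimide), O=S(=O)(N(c1ccccc1)S(=O)(=O)C(F)(F)F)C(F)(F)F
Why: O-silylation, bromine–lithium exchange and anionic 1,3-shift of silicon from oxygen to carbon (retro-Brook rearrangement) place the SiMe3 group next to the phenoxide, which is then triflated. PhNTf2 is used instead of the anhydride to spare the acetal.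

Step 8
Reactants: 14 4'-(benzyloxy)acetophenone
Product: 15 methyl 3-[4-(benzyloxy)phenyl]-3-oxopropanoate
Conditions: NaH, (MeO)2CO, THF, reflux; aq. HCl
Reagents that add atoms: dimethyl carbonate, COC(=O)OC
Why: Crossed Claisen condensation: the sodium enolate of 14 is acylated by dimethyl carbonate and the product is held as its stabilised enolate until the acidic quench.

Step 9
Reactants: 15 methyl 3-[4-(benzyloxy)phenyl]-3-oxopropanoate
Product: 16 methyl (S)-3-[4-(benzyloxy)phenyl]-3-hydroxypropanoate
Conditions: H2 (50 bar), RuCl2[(R)-BINAP] (0.5 mol%), MeOH, 50 °C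
Reagents that add atoms: none
Why: Noyori asymmetric hydrogenation of a chelating beta-keto ester; with the (R)-BINAP complex hydride is delivered to the face that gives the (S)-carbinol. Benzyl ethers are not touched by the homogeneous ruthenium catalyst.

Step 10
Reactants: 13 3,5-bis(benzyloxy)-4-[4-(1,3-dioxolan-2-yl)phenoxy]-2-(trimethylsilyl)phenyl trifluoromethanesulfonate; 16 methyl (S)-3-[4-(benzyloxy)phenyl]-3-hydroxypropanoate
Product: 18 (S)-5,7-bis(benzyloxy)-2-[4-(benzyloxy)phenyl]-6-[4-(1,3-dioxolan-2-yl)phenoxy]chroman-4-one, via trimethylsilyl ether 17 (not isolated)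
Conditions: 16 (1.3 equiv), (Me3Si)2NH, Me3SiCl (cat.), CH2Cl2, rt, then evaporate; 13, CsF, 18-crown-6, THF, −20 °C → rt; pH 7 buffer
Reagents that add atoms: none
Why: Proposed new method: fluoride removes the aryl SiMe3 group of 13 and triflate leaves to give the 3-benzyloxyaryne, while fluoride also unmasks the cesium alkoxide of 16 from silyl ether 17, so that no O–H is present to protonate the aryl anion. The alkoxide adds to the aryne carbon remote from the flanking benzyloxy group (the future C8a''), as favoured by the distortion of 3-alkoxyarynes and by inductive stabilisation of the carbanion developing at C4a'' next to the C5''–O bond. The aryl anion then attacks the methyl ester through a six-membered transition state (6-exo-trig acyl substitution), expels methoxide and closes ring C of unit 2, forming O1''–C8a'' and C4''–C4a''. The closest known reactions are the fluoride-triggered annulations of arynes with methyl salicylates to xanthones and with unsaturated carboxylic acids to 4-chromanones; here the nucleophile is an aliphatic aldolate instead of a phenoxide or carboxylate. No stereocentre is created: C2'' is the carbinol carbon of 16 and keeps its (S) configuration because its C–O bond is never broken. The step needs regioselectivity on the aryne, which the C5'' benzyloxy group secures, and O-arylation must outrun retro-aldol cleavage and beta-elimination of the aldolate; for that the alkoxide is released only at low temperature in the presence of the aryne precursor, with 16 in excess.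

Step 11
Reactants: 18 (S)-5,7-bis(benzyloxy)-2-[4-(benzyloxy)phenyl]-6-[4-(1,3-dioxolan-2-yl)phenoxy]chroman-4-one
Product: 19 4-{[(S)-5,7-bis(benzyloxy)-2-[4-(benzyloxy)phenyl]-4-oxochroman-6-yl]oxy}benzaldehyde
Conditions: p-TsOH (cat.), acetone–H2O, rt
Reagents that add atoms: water, O
Why: Acid-catalysed acetal hydrolysis under conditions too mild to open ring C or to cleave benzyl ethers.

Step 12
Reactants: 19 4-{[(S)-5,7-bis(benzyloxy)-2-[4-(benzyloxy)phenyl]-4-oxochroman-6-yl]oxy}benzaldehyde
Product: 20 ethyl 3-(4-{[(S)-5,7-bis(benzyloxy)-2-[4-(benzyloxy)phenyl]-4-oxochroman-6-yl]oxy}phenyl)-3-oxopropanoate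
Conditions: N2CHCO2Et, SnCl2 (10 mol%), CH2Cl2, rt
Reagents that add atoms: ethyl diazoacetate, CCOC(=O)C=[N+]=[N-]
Why: Roskamp homologation: SnCl2 activates the aldehyde, the diazoacetate adds, and a 1,2-hydride shift with loss of nitrogen gives the beta-keto ester. The chromanone ketone is far less electrophilic and should not react, and no base is present.

Step 13
Reactants: 20 ethyl 3-(4-{[(S)-5,7-bis(benzyloxy)-2-[4-(benzyloxy)phenyl]-4-oxochroman-6-yl]oxy}phenyl)-3-oxopropanoate
Product: 21 ethyl (S)-3-(4-{[(S)-5,7-bis(benzyloxy)-2-[4-(benzyloxy)phenyl]-4-oxochroman-6-yl]oxy}phenyl)-3-hydroxypropanoate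
Conditions: H2 (50 bar), RuCl2[(R)-BINAP] (1 mol%), EtOH–CH2Cl2, 50 °C
Reagents that add atoms: none
Why: Noyori asymmetric hydrogenation; only the beta-keto ester can chelate ruthenium, so the C4'' aryl ketone should be left alone. The (R)-BINAP complex sets the new carbinol (S) by catalyst control, independent of the remote C2'' centre.

Step 14
Reactants: 22 3,5-bis(benzyloxy)phenol
Product: 23 3,5-bis(benzyloxy)-2-bromophenol
Conditions: NBS (1.0 equiv), i-Pr2NH (cat.), CH2Cl2, −78 °C
Reagents that add atoms: N-bromosuccinimide, O=C1CCC(=O)N1Br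
Why: Amine-assisted electrophilic bromination of a phenol in a non-polar solvent, which favours the carbon between the hydroxyl and one benzyloxy group over the more hindered carbon between the two benzyloxy groups.

Step 15
Reactants: 23 3,5-bis(benzyloxy)-2-bromophenol
Product: 26 3,5-bis(benzyloxy)-2-(trimethylsilyl)phenyl trifluoromethanesulfonate, via aryl trimethylsilyl ether 24 (not isolated), via lithium silylphenoxide 25 (not isolated)
Conditions: (Me3Si)2NH, THF, 65 °C, then evaporate; n-BuLi, THF, −78 °C; Tf2O, −78 °C → rt
Reagents that add atoms: hexamethyldisilazane, C[Si](C)(C)N[Si](C)(C)C; trifluoromethanesulfonic anhydride, O=S(=O)(OS(=O)(=O)C(F)(F)F)C(F)(F)F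
Why: O-silylation, bromine–lithium exchange, retro-Brook shift of silicon to carbon and triflation of the resulting phenoxide, the standard entry to ortho-silylaryl triflates.

Step 16
Reactants: 21 ethyl (S)-3-(4-{[(S)-5,7-bis(benzyloxy)-2-[4-(benzyloxy)phenyl]-4-oxochroman-6-yl]oxy}phenyl)-3-hydroxypropanoate; 26 3,5-bis(benzyloxy)-2-(trimethylsilyl)phenyl trifluoromethanesulfonate
Product: 28 (S)-5,7-bis(benzyloxy)-2-(4-{[(S)-5,7-bis(benzyloxy)-2-[4-(benzyloxy)phenyl]-4-oxochroman-6-yl]oxy}phenyl)chroman-4-one, via trimethylsilyl ether 27 (not isolated)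
Conditions: 21, (Me3Si)2NH, Me3SiCl (cat.), CH2Cl2, rt, then evaporate; 26 (1.5 equiv), CsF, 18-crown-6, THF, −20 °C → rt; pH 7 buffer
Reagents that add atoms: none
Why: Proposed new method: the same aryne insertion cascade as in step 10 (closest known type: fluoride-triggered aryne annulation of methyl salicylates to xanthones); the alkoxide unmasked from 27 adds to the aryne carbon remote from the flanking benzyloxy group and the aryl anion acylates itself on the ethyl ester (6-exo-trig), closing ring C of unit 1 with the 5,7-pattern. C2 keeps its (S) configuration because its C–O bond is not broken. C2'' is at risk only through enolisation of the unit 2 ketone, which the low temperature and the absence of a stoichiometric strong base are meant to suppress.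

Step 17
Reactants: 28 (S)-5,7-bis(benzyloxy)-2-(4-{[(S)-5,7-bis(benzyloxy)-2-[4-(benzyloxy)phenyl]-4-oxochroman-6-yl]oxy}phenyl)chroman-4-one
Product: 29 (S)-6-{4-[(S)-5,7-dihydroxy-4-oxochroman-2-yl]phenoxy}-5,7-dihydroxy-2-(4-hydroxyphenyl)chroman-4-one
Conditions: H2 (1 atm), 10% Pd/C, EtOAc–MeOH, rt
Reagents that add atoms: none
Why: Hydrogenolysis of five benzyl aryl ethers on palladium under neutral conditions; the secondary benzylic O1–C2 ring ethers should be cleaved much more slowly and the chelated ketones should not be reduced. With no acid or base present, neither stereocentre can equilibrate through the chalcone.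

## Compound list

1 | 4-bromo-2,6-dimethoxyphenol | COc1cc(Br)cc(OC)c1O | starting material
2 | 4-fluorobenzaldehyde | O=Cc1ccc(F)cc1 | starting material
3 | 4-(4-bromo-2,6-dimethoxyphenoxy)benzaldehyde | COc1cc(Br)cc(OC)c1Oc1ccc(C=O)cc1 | intermediate
4 | 4-(4-bromo-2,6-dihydroxyphenoxy)benzaldehyde | Oc1cc(Br)cc(O)c1Oc1ccc(C=O)cc1 | intermediate
5 | 4-[2,6-bis(benzyloxy)-4-bromophenoxy]benzaldehyde | O=Cc1ccc(Oc2c(OCc3ccccc3)cc(Br)cc2OCc2ccccc2)cc1 | intermediate
6 | 2-{4-[2,6-bis(benzyloxy)-4-bromophenoxy]phenyl}-1,3-dioxolane | Brc1cc(OCc2ccccc2)c(Oc2ccc(C3OCCO3)cc2)c(OCc2ccccc2)c1 | intermediate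
7 | {3,5-bis(benzyloxy)-4-[4-(1,3-dioxolan-2-yl)phenoxy]phenyl}lithium (not isolated) | [Li]c1cc(OCc2ccccc2)c(Oc2ccc(C3OCCO3)cc2)c(OCc2ccccc2)c1 | intermediate
8 | dimethyl {3,5-bis(benzyloxy)-4-[4-(1,3-dioxolan-2-yl)phenoxy]phenyl}boronate (not isolated) | COB(OC)c1cc(OCc2ccccc2)c(Oc2ccc(C3OCCO3)cc2)c(OCc2ccccc2)c1 | intermediate
9 | 3,5-bis(benzyloxy)-4-[4-(1,3-dioxolan-2-yl)phenoxy]phenol | Oc1cc(OCc2ccccc2)c(Oc2ccc(C3OCCO3)cc2)c(OCc2ccccc2)c1 | intermediate
10 | 3,5-bis(benzyloxy)-2-bromo-4-[4-(1,3-dioxolan-2-yl)phenoxy]phenol | Oc1cc(OCc2ccccc2)c(Oc2ccc(C3OCCO3)cc2)c(OCc2ccccc2)c1Br | intermediate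
11 | {3,5-bis(benzyloxy)-2-bromo-4-[4-(1,3-dioxolan-2-yl)phenoxy]phenoxy}trimethylsilane (not isolated) | C[Si](C)(C)Oc1cc(OCc2ccccc2)c(Oc2ccc(C3OCCO3)cc2)c(OCc2ccccc2)c1Br | intermediate
12 | lithium 3,5-bis(benzyloxy)-4-[4-(1,3-dioxolan-2-yl)phenoxy]-2-(trimethylsilyl)phenoxide (not isolated) | [Li+].[O-]c1cc(OCc2ccccc2)c(Oc2ccc(C3OCCO3)cc2)c(OCc2ccccc2)c1[Si](C)(C)C | intermediate
13 | 3,5-bis(benzyloxy)-4-[4-(1,3-dioxolan-2-yl)phenoxy]-2-(trimethylsilyl)phenyl trifluoromethanesulfonate | C[Si](C)(C)c1c(OCc2ccccc2)c(Oc2ccc(C3OCCO3)cc2)c(OCc2ccccc2)cc1OS(=O)(=O)C(F)(F)F | intermediate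
14 | 4'-(benzyloxy)acetophenone | CC(=O)c1ccc(OCc2ccccc2)cc1 | starting material
15 | methyl 3-[4-(benzyloxy)phenyl]-3-oxopropanoate | COC(=O)CC(=O)c1ccc(OCc2ccccc2)cc1 | intermediate
16 | methyl (S)-3-[4-(benzyloxy)phenyl]-3-hydroxypropanoate | COC(=O)C[C@@H](c1ccc(OCc2ccccc2)cc1)O | intermediate
17 | methyl (S)-3-[4-(benzyloxy)phenyl]-3-(trimethylsilyloxy)propanoate (not isolated) | COC(=O)C[C@@H](c1ccc(OCc2ccccc2)cc1)O[Si](C)(C)C | intermediate
18 | (S)-5,7-bis(benzyloxy)-2-[4-(benzyloxy)phenyl]-6-[4-(1,3-dioxolan-2-yl)phenoxy]chroman-4-one | O=C1C[C@@H](c2ccc(OCc3ccccc3)cc2)Oc2cc(OCc3ccccc3)c(Oc3ccc(C4OCCO4)cc3)c(OCc3ccccc3)c21 | intermediate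
19 | 4-{[(S)-5,7-bis(benzyloxy)-2-[4-(benzyloxy)phenyl]-4-oxochroman-6-yl]oxy}benzaldehyde | O=C1C[C@@H](c2ccc(OCc3ccccc3)cc2)Oc2cc(OCc3ccccc3)c(Oc3ccc(C=O)cc3)c(OCc3ccccc3)c21 | intermediate
20 | ethyl 3-(4-{[(S)-5,7-bis(benzyloxy)-2-[4-(benzyloxy)phenyl]-4-oxochroman-6-yl]oxy}phenyl)-3-oxopropanoate | O=C1C[C@@H](c2ccc(OCc3ccccc3)cc2)Oc2cc(OCc3ccccc3)c(Oc3ccc(C(=O)CC(=O)OCC)cc3)c(OCc3ccccc3)c21 | intermediate
21 | ethyl (S)-3-(4-{[(S)-5,7-bis(benzyloxy)-2-[4-(benzyloxy)phenyl]-4-oxochroman-6-yl]oxy}phenyl)-3-hydroxypropanoate | O=C1C[C@@H](c2ccc(OCc3ccccc3)cc2)Oc2cc(OCc3ccccc3)c(Oc3ccc([C@@H](O)CC(=O)OCC)cc3)c(OCc3ccccc3)c21 | intermediate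
22 | 3,5-bis(benzyloxy)phenol | Oc1cc(OCc2ccccc2)cc(OCc2ccccc2)c1 | starting material
23 | 3,5-bis(benzyloxy)-2-bromophenol | Oc1cc(OCc2ccccc2)cc(OCc2ccccc2)c1Br | intermediate
24 | [3,5-bis(benzyloxy)-2-bromophenoxy]trimethylsilane (not isolated) | C[Si](C)(C)Oc1cc(OCc2ccccc2)cc(OCc2ccccc2)c1Br | intermediate
25 | lithium 3,5-bis(benzyloxy)-2-(trimethylsilyl)phenoxide (not isolated) | [Li+].[O-]c1cc(OCc2ccccc2)cc(OCc2ccccc2)c1[Si](C)(C)C | intermediate
26 | 3,5-bis(benzyloxy)-2-(trimethylsilyl)phenyl trifluoromethanesulfonate | C[Si](C)(C)c1c(OCc2ccccc2)cc(OCc2ccccc2)cc1OS(=O)(=O)C(F)(F)F | intermediate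
27 | ethyl (S)-3-(4-{[(S)-5,7-bis(benzyloxy)-2-[4-(benzyloxy)phenyl]-4-oxochroman-6-yl]oxy}phenyl)-3-(trimethylsilyloxy)propanoate (not isolated) | O=C1C[C@@H](c2ccc(OCc3ccccc3)cc2)Oc2cc(OCc3ccccc3)c(Oc3ccc([C@@H](O[Si](C)(C)C)CC(=O)OCC)cc3)c(OCc3ccccc3)c21 | intermediate
28 | (S)-5,7-bis(benzyloxy)-2-(4-{[(S)-5,7-bis(benzyloxy)-2-[4-(benzyloxy)phenyl]-4-oxochroman-6-yl]oxy}phenyl)chroman-4-one | O=C1C[C@@H](c2ccc(Oc3c(OCc4ccccc4)cc4c(c3OCc3ccccc3)C(=O)C[C@@H](c3ccc(OCc5ccccc5)cc3)O4)cc2)Oc2cc(OCc3ccccc3)cc(OCc3ccccc3)c21 | intermediate
29 | (S)-6-{4-[(S)-5,7-dihydroxy-4-oxochroman-2-yl]phenoxy}-5,7-dihydroxy-2-(4-hydroxyphenyl)chroman-4-one | O=C1C[C@@H](c2ccc(Oc3c(O)cc4c(c3O)C(=O)C[C@@H](c3ccc(O)cc3)O4)cc2)Oc2cc(O)cc(O)c21 | target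

## Step count and least certain steps

Total: 17 steps. Longest linear sequence: 13 steps (steps 1–7, 10–13, 16 and 17). Steps 8–9 and 14–15 are side branches.

Step 10 (key step, proposed as new chemistry). The most likely failure is that the freed aldolate undergoes beta-elimination to the cinnamate or retro-aldol cleavage faster than it meets the aryne. The aryl anion may also be quenched before it reaches the ester and leave an uncyclised aryl ether, and released methoxide may open ring C of the product and erode C2''. The fallback uses known chemistry and sets out from 15 and 10. Hydrogenation of 15 with RuCl2[(S)-BINAP] should give methyl (R)-3-[4-(benzyloxy)phenyl]-3-hydroxypropanoate F1. Mitsunobu etherification of phenol 10 with F1 (PPh3, DIAD, THF, 0 °C) should proceed with inversion to methyl (S)-3-[4-(benzyloxy)phenyl]-3-{3,5-bis(benzyloxy)-2-bromo-4-[4-(1,3-dioxolan-2-yl)phenoxy]phenoxy}propanoate F2. Bromine–lithium exchange (n-BuLi, THF, −100 °C) followed by Parham cyclisation of the aryllithium onto the ester returns to the route at 18. The regiochemistry is then fixed by the bromine of 10, at the cost of an ionisation-prone Mitsunobu step.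

Step 16 (proposed as new chemistry). The most likely failure is enolisation of the unit 2 chromanone by the transient alkoxide or by fluoride, followed by ring opening to the chalcone phenoxide, with loss of configuration at C2'' and O-arylation of that phenoxide by the aryne. The fallback uses known chemistry and sets out from 20 and 22. Hydrogenation of 20 with RuCl2[(S)-BINAP] should give ethyl (R)-3-(4-{[(S)-5,7-bis(benzyloxy)-2-[4-(benzyloxy)phenyl]-4-oxochroman-6-yl]oxy}phenyl)-3-hydroxypropanoate F3. Mitsunobu etherification with phenol 22 (PPh3, DIAD, THF, 0 °C) should give, with inversion, ethyl (S)-3-[3,5-bis(benzyloxy)phenoxy]-3-(4-{[(S)-5,7-bis(benzyloxy)-2-[4-(benzyloxy)phenyl]-4-oxochroman-6-yl]oxy}phenyl)propanoate F4. Neutral ester cleavage (Me3SnOH, 1,2-dichloroethane, 80 °C) should give (S)-3-[3,5-bis(benzyloxy)phenoxy]-3-(4-{[(S)-5,7-bis(benzyloxy)-2-[4-(benzyloxy)phenyl]-4-oxochroman-6-yl]oxy}phenyl)propanoic acid F5. Intramolecular Friedel–Crafts acylation through the mixed anhydride ((CF3CO)2O, CH2Cl2, 0 °C) closes onto one of the two equivalent carbons ortho to the ether oxygen and returns to the route at 28.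

Step 13. The most likely failure is slow turnover of the bulky, poorly soluble aryl beta-keto ester. Long heating could then bring partial reduction of the C4'' ketone or acid-promoted epimerisation at C2''. The fallback sets out from 19 and avoids the keto ester. A catalytic asymmetric Mukaiyama acetate aldol addition of 1-methoxy-1-(trimethylsilyloxy)ethene is used (Ti(OiPr)4 with a chiral binaphthyl Schiff-base ligand and 3,5-di-tert-butylsalicylic acid, the ligand enantiomer chosen for the (S)-adduct). It should give methyl (S)-3-(4-{[(S)-5,7-bis(benzyloxy)-2-[4-(benzyloxy)phenyl]-4-oxochroman-6-yl]oxy}phenyl)-3-(trimethylsilyloxy)propanoate F6. This is already the masked alkoxide and enters the second stage of step 16 with 26, returning to the route at 28.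

Step 14. The most likely failure is incomplete regiocontrol, with bromination para to the hydroxyl or a second bromination, on a ring in which all three open carbons are strongly activated. The fallback sets out from 22 and places the silicon by directed metalation. Carbamoylation (i-PrNCO, Et3N cat.) should give 3,5-bis(benzyloxy)phenyl N-isopropylcarbamate F7. Ortho-lithiation between the carbamate and a benzyloxy group after transient N-silylation (TBSOTf, TMEDA; n-BuLi, TMEDA, Et2O, −78 °C; Me3SiCl) should give 3,5-bis(benzyloxy)-2-(trimethylsilyl)phenyl N-isopropylcarbamate F8. Carbamate cleavage and triflation in one flask (DBU, Et2NH, MeCN, 40 °C; PhNTf2) returns to the route at 26.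

Step 17. The most likely failure is competing hydrogenolysis of the benzylic O1–C2 bonds (ring opening to dihydrochalcones) before the hindered 5- and 5''-benzyl ethers are gone. The fallback sets out from 28 and replaces the metal surface by Lewis-acid debenzylation with a cation scavenger (BCl3, pentamethylbenzene, CH2Cl2, −78 °C). Benzyl ethers cleave within minutes at that temperature, unlike methyl ethers. It returns to the route at 29 and makes no new intermediate.

## Further compounds

F1 | step 10 | methyl (R)-3-[4-(benzyloxy)phenyl]-3-hydroxypropanoate | COC(=O)C[C@H](c1ccc(OCc2ccccc2)cc1)O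
F2 | step 10 | methyl (S)-3-[4-(benzyloxy)phenyl]-3-{3,5-bis(benzyloxy)-2-bromo-4-[4-(1,3-dioxolan-2-yl)phenoxy]phenoxy}propanoate | COC(=O)C[C@@H](c1ccc(OCc2ccccc2)cc1)Oc1cc(OCc2ccccc2)c(Oc2ccc(C3OCCO3)cc2)c(OCc2ccccc2)c1Br
F3 | step 16 | ethyl (R)-3-(4-{[(S)-5,7-bis(benzyloxy)-2-[4-(benzyloxy)phenyl]-4-oxochroman-6-yl]oxy}phenyl)-3-hydroxypropanoate | O=C1C[C@@H](c2ccc(OCc3ccccc3)cc2)Oc2cc(OCc3ccccc3)c(Oc3ccc([C@H](O)CC(=O)OCC)cc3)c(OCc3ccccc3)c21
F4 | step 16 | ethyl (S)-3-[3,5-bis(benzyloxy)phenoxy]-3-(4-{[(S)-5,7-bis(benzyloxy)-2-[4-(benzyloxy)phenyl]-4-oxochroman-6-yl]oxy}phenyl)propanoate | O=C1C[C@@H](c2ccc(OCc3ccccc3)cc2)Oc2cc(OCc3ccccc3)c(Oc3ccc([C@@H](Oc4cc(OCc5ccccc5)cc(OCc5ccccc5)c4)CC(=O)OCC)cc3)c(OCc3ccccc3)c21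
F5 | step 16 | (S)-3-[3,5-bis(benzyloxy)phenoxy]-3-(4-{[(S)-5,7-bis(benzyloxy)-2-[4-(benzyloxy)phenyl]-4-oxochroman-6-yl]oxy}phenyl)propanoic acid | O=C1C[C@@H](c2ccc(OCc3ccccc3)cc2)Oc2cc(OCc3ccccc3)c(Oc3ccc([C@@H](Oc4cc(OCc5ccccc5)cc(OCc5ccccc5)c4)CC(=O)O)cc3)c(OCc3ccccc3)c21
F6 | step 13 | methyl (S)-3-(4-{[(S)-5,7-bis(benzyloxy)-2-[4-(benzyloxy)phenyl]-4-oxochroman-6-yl]oxy}phenyl)-3-(trimethylsilyloxy)propanoate | O=C1C[C@@H](c2ccc(OCc3ccccc3)cc2)Oc2cc(OCc3ccccc3)c(Oc3ccc([C@@H](O[Si](C)(C)C)CC(=O)OC)cc3)c(OCc3ccccc3)c21
F7 | step 14 | 3,5-bis(benzyloxy)phenyl N-isopropylcarbamate | CC(C)NC(=O)Oc1cc(OCc2ccccc2)cc(OCc2ccccc2)c1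
F8 | step 14 | 3,5-bis(benzyloxy)-2-(trimethylsilyl)phenyl N-isopropylcarbamate | CC(C)NC(=O)Oc1cc(OCc2ccccc2)cc(OCc2ccccc2)c1[Si](C)(C)C
F0 | step 17 | none | none
A1 | alternative 1 | protected bis-chalcone (both enones E; one allyl ether ortho to each aryl ketone, benzyl ethers elsewhere) | C=CCOc1cc(OCc2ccccc2)cc(OCc2ccccc2)c1C(=O)/C=C/c1ccc(Oc2c(OCc3ccccc3)cc(OCC=C)c(C(=O)/C=C/c3ccc(OCc4ccccc4)cc3)c2OCc2ccccc2)cc1
A2 | alternative 1 | bis[(alphaR,betaS)-epoxy ketone] derived from A1 | C=CCOc1cc(OCc2ccccc2)cc(OCc2ccccc2)c1C(=O)[C@@H]1O[C@H]1c1ccc(Oc2c(OCc3ccccc3)cc(OCC=C)c(C(=O)[C@@H]3O[C@H]3c3ccc(OCc4ccccc4)cc3)c2OCc2ccccc2)cc1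
A3 | alternative 2 | (S,S)-bis(diene): each ring A carries a 1-(tert-butyldimethylsilyloxy)vinyl group ortho to an (S)-1-arylallyl ether | C=C[C@@H](c1ccc(Oc2c(OCc3ccccc3)cc(O[C@@H](C=C)c3ccc(OCc4ccccc4)cc3)c(C(=C)O[Si](C)(C)C(C)(C)C)c2OCc2ccccc2)cc1)Oc1cc(OCc2ccccc2)cc(OCc2ccccc2)c1C(=C)O[Si](C)(C)C(C)(C)C
A4 | alternative 2 | (2S,2''S)-bis(4-tert-butyldimethylsilyloxy-2H-chromene), pentabenzyl ether | CC(C)(C)[Si](C)(C)OC1=C[C@@H](c2ccc(Oc3c(OCc4ccccc4)cc4c(c3OCc3ccccc3)C(O[Si](C)(C)C(C)(C)C)=C[C@@H](c3ccc(OCc5ccccc5)cc3)O4)cc2)Oc2cc(OCc3ccccc3)cc(OCc3ccccc3)c21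
A5 | alternative 3 | (E)-3-(4-{[(S)-5,7-dihydroxy-2-(4-hydroxyphenyl)-4-oxochroman-6-yl]oxy}phenyl)acrylic acid | OC(=O)/C=C/c1ccc(Oc2c(O)cc3c(c2O)C(=O)C[C@@H](c2ccc(O)cc2)O3)cc1
A6 | alternative 3 | (E)-2',4',6'-trihydroxychalcone of unit 1 carrying the intact (2S)-flavanone unit 2 | O=C(/C=C/c1ccc(Oc2c(O)cc3c(c2O)C(=O)C[C@@H](c2ccc(O)cc2)O3)cc1)c1c(O)cc(O)cc1O
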